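**Retrosynthetic overview**
1. Target ⇒ hydrogenolysis of two benzyl ethers and 3-O-acetylation of (2R,3R)-3',4'-di-O-benzylpadmatin.
2. That dihydroflavonol ⇒ oxygenation at C-3 of the enol of a (2S)-flavanone, trans to the aryl group (the flavanone 3-hydroxylase event).
3. (2S)-Flavanone ⇒ 2',6'-dihydroxychalcone by enantioselective 6-endo oxa-Michael closure (the chalcone isomerase event); both events are run in one flask.
4. Chalcone ⇒ Claisen–Schmidt union of a ring A acetophenone and a ring B aldehyde.
5. Ring order: rings A and B are bought as arenes; ring C is the only ring formed, closed at O-1–C-2 first and then oxygenated at C-3.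

Assumption: both starting materials are catalogue items, and the cinchona squaramide is used as the pseudo-enantiomer that delivers the 2S flavanone (checked by circular dichroism).

**Route**

Step 1
Reactants: 1 2',6'-dihydroxy-4'-methoxyacetophenone; 2 3,4-bis(benzyloxy)benzaldehyde
Product: 3 (E)-3-[3,4-bis(benzyloxy)phenyl]-1-(2,6-dihydroxy-4-methoxyphenyl)prop-2-en-1-one
Conditions: KOH (50% aq.), EtOH, 0 °C→rt, 48 h; then AcOH, 0 °C, to pH 5; crystallise
Reagents that add atoms: none
Why: Claisen–Schmidt aldol condensation of the acetophenone enolate with a non-enolisable aldehyde, with E1cB dehydration giving the E-enone; in strong base the product stays ring-open as its phenolate, and cold acidification precipitates the chalcone before it can cyclise (no stereocentre formed).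

Step 2
Reactants: 3 (E)-3-[3,4-bis(benzyloxy)phenyl]-1-(2,6-dihydroxy-4-methoxyphenyl)prop-2-en-1-one
Product: 7 (2R,3R)-2-[3,4-bis(benzyloxy)phenyl]-3,5-dihydroxy-7-methoxychroman-4-one, via (2S)-flavanone 4 (not isolated), via bis-TMS enol ether 5 (not isolated), via silyloxy epoxide 6 (not isolated)
Conditions: cinchona squaramide Q (10 mol%; pseudo-enantiomer chosen for the 2S flavanone), PhMe, –20 °C; Et3N, TMSOTf, –40→0 °C; evaporate, pentane, filter; DMDO, acetone/CH2Cl2, –40 °C; citric acid, MeOH, 0 °C. Q = the N-[3,5-bis(trifluoromethyl)phenyl]squaramide of 9-amino-9-deoxy-epi-quinine or 9-amino-9-deoxy-epi-quinidine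
Reagents that add atoms: dimethyldioxirane (DMDO), CC1(C)OO1 (supplies O-3); trimethylsilyl trifluoromethanesulfonate (TMSOTf), C[Si](C)(C)OS(=O)(=O)C(F)(F)F (silyl groups of 5 and 6 only, lost before 7)
Why: Proposed new method: the quinuclidine nitrogen of Q deprotonates the non-chelated 2'-OH while the squaramide N–H pair binds the carbonyl that the 6'-OH already activates by an internal hydrogen bond, so the phenoxide adds 6-endo to the Si face of C-β and sets C-2 as S (intramolecular oxa-Michael; closest known type is the cinchona thiourea-catalysed cyclisation of α-alkoxycarbonyl-activated 2'-hydroxychalcones, the ester being replaced here by the internal hydrogen bond); soft enolisation then traps the base-labile 5-hydroxyflavanone before retro-Michael racemisation, Rubottom oxidation with DMDO delivers oxygen to the enol ether face anti to the C-2 aryl group and sets C-3 as R (2,3-trans), and acidic methanolysis of the silyloxy epoxide and the aryl silyl ether releases the α-hydroxy ketone.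

Step 3
Reactants: 7 (2R,3R)-2-[3,4-bis(benzyloxy)phenyl]-3,5-dihydroxy-7-methoxychroman-4-one
Product: 8 (2R,3R)-2-[3,4-bis(benzyloxy)phenyl]-5-hydroxy-7-methoxy-4-oxochroman-3-yl acetate
Conditions: Ac2O (1.1 equiv), pyridine, CH2Cl2, 0 °C, 2 h
Reagents that add atoms: acetic anhydride, CC(=O)OC(C)=O
Why: Chemoselective O-acylation: the secondary 3-OH is acetylated while the 5-OH, locked in a strong hydrogen bond to the C-4 carbonyl, is the least nucleophilic hydroxyl of a flavonoid; no stereocentre is touched, and the 4'-O-benzyl group blocks the quinone-methide pathway for C-2 epimerisation.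

Step 4
Reactants: 8 (2R,3R)-2-[3,4-bis(benzyloxy)phenyl]-5-hydroxy-7-methoxy-4-oxochroman-3-yl acetate
Product: 9 3-O-acetylpadmatin, (2R,3R)-2-(3,4-dihydroxyphenyl)-5-hydroxy-7-methoxy-4-oxochroman-3-yl acetate
Conditions: H2 (1 atm), 10% Pd/C, EtOAc, rt; stop at 2 equiv H2
Reagents that add atoms: none
Why: Catalytic hydrogenolysis of the two aryl benzyl ethers in neutral aprotic solvent leaves the acetate, the chelated ketone and both stereocentres untouched; stopping at 2 equiv H2 spares the benzylic C-2–O-1 bond.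

**Compound list**
1 | 2',6'-dihydroxy-4'-methoxyacetophenone | CC(=O)c1c(O)cc(OC)cc1O | starting material
2 | 3,4-bis(benzyloxy)benzaldehyde | O=Cc1ccc(OCc2ccccc2)c(OCc2ccccc2)c1 | starting material
3 | (E)-3-[3,4-bis(benzyloxy)phenyl]-1-(2,6-dihydroxy-4-methoxyphenyl)prop-2-en-1-one | COc1cc(O)c(C(=O)/C=C/c2ccc(OCc3ccccc3)c(OCc3ccccc3)c2)c(O)c1 | intermediate
4 | (2S)-2-[3,4-bis(benzyloxy)phenyl]-5-hydroxy-7-methoxychroman-4-one | COc1cc(O)c2c(c1)O[C@H](c1ccc(OCc3ccccc3)c(OCc3ccccc3)c1)CC2=O | intermediate
5 | (2S)-2-[3,4-bis(benzyloxy)phenyl]-7-methoxy-4,5-bis(trimethylsilyloxy)-2H-chromene | COc1cc(O[Si](C)(C)C)c2c(c1)O[C@H](c1ccc(OCc3ccccc3)c(OCc3ccccc3)c1)C=C2O[Si](C)(C)C | intermediate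
6 | (1aR,2R,7bR)-2-[3,4-bis(benzyloxy)phenyl]-5-methoxy-7,7b-bis(trimethylsilyloxy)-1a,7b-dihydro-2H-oxireno[2,3-c]chromene (the 3,4-epoxide of 5, oxygen anti to the aryl group) | COc1cc(O[Si](C)(C)C)c2c(c1)O[C@H](c1ccc(OCc3ccccc3)c(OCc3ccccc3)c1)[C@H]1O[C@]12O[Si](C)(C)C | intermediate
7 | (2R,3R)-2-[3,4-bis(benzyloxy)phenyl]-3,5-dihydroxy-7-methoxychroman-4-one (3',4'-di-O-benzylpadmatin) | COc1cc(O)c2c(c1)O[C@H](c1ccc(OCc3ccccc3)c(OCc3ccccc3)c1)[C@@H](O)C2=O | intermediate
8 | (2R,3R)-2-[3,4-bis(benzyloxy)phenyl]-5-hydroxy-7-methoxy-4-oxochroman-3-yl acetate | COc1cc(O)c2c(c1)O[C@H](c1ccc(OCc3ccccc3)c(OCc3ccccc3)c1)[C@@H](OC(C)=O)C2=O | intermediate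
9 | 3-O-acetylpadmatin, (2R,3R)-2-(3,4-dihydroxyphenyl)-5-hydroxy-7-methoxy-4-oxochroman-3-yl acetate | COc1cc(O)c2c(c1)O[C@H](c1ccc(O)c(O)c1)[C@@H](OC(C)=O)C2=O | target

**Totals**
Total step count: 4. Longest linear sequence: 4 steps (1 → 3 → 7 → 8 → 9).

**Steps most likely to fail**

Step 2 is the most exposed. The chalcone has no ester activation, background cyclisation gives racemate, and the 5-hydroxyflavanone can racemise by retro-Michael opening before it is silylated. A modest ee can be raised by crystallising 7. The fallback sets out from 1 and makes the C-2–aryl bond instead of the O-1–C-2 bond. Formylation of 1 (HCO2Et, NaH, THF) gives the cyclic hemiacetal 2,5-dihydroxy-7-methoxychroman-4-one F1. Dehydration of F1 (HCl, AcOH) gives 5-hydroxy-7-methoxy-4H-chromen-4-one F2. Enantioselective conjugate addition of purchased [3,4-bis(benzyloxy)phenyl]boronic acid to F2 follows, using Pd(OCOCF3)2, 4-tert-butyl-2-(pyridin-2-yl)-4,5-dihydrooxazole (the enantiomer that gives 2S), NH4PF6, H2O, ClCH2CH2Cl, 60 °C. This gives the flavanone as an isolated, crystallisable solid. The fallback comes back to the route at 4, which is then taken through the silylation, DMDO and methanolysis part of step 2.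

Step 1 is second. The doubly deprotonated acetophenone is a sluggish aldol donor, and the 2',6'-dihydroxychalcone can close to racemic flavanone during acidification. The fallback sets out from 1 and masks one phenol. MOMCl (1.1 equiv) with i-Pr2NEt in CH2Cl2 at 0 °C gives 1-[2-hydroxy-4-methoxy-6-(methoxymethoxy)phenyl]ethan-1-one F3, the second hydroxyl being protected by its chelate. Claisen–Schmidt condensation of F3 with 2 (KOH, EtOH, rt) gives the stable chalcone (E)-3-[3,4-bis(benzyloxy)phenyl]-1-[2-hydroxy-4-methoxy-6-(methoxymethoxy)phenyl]prop-2-en-1-one F4. Brief HCl in MeOH at rt removes the acetal, and the fallback comes back to the route at 3.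

Step 3 is third. The risk is partial acetylation of the 5-OH, or base-induced opening of ring C on long exposure to pyridine. The fallback sets out from 7 and uses over-acylation followed by selective cleavage. Ac2O, pyridine and catalytic DMAP at 0 °C give (2R,3R)-2-[3,4-bis(benzyloxy)phenyl]-7-methoxy-4-oxochromane-3,5-diyl diacetate F5. The aryl acetate of F5 alone is then cleaved with NH4OAc in aqueous MeOH at rt, and the fallback comes back to the route at 8.

**Further compounds**
F1 | step 2 | 2,5-dihydroxy-7-methoxychroman-4-one (racemic hemiacetal) | COc1cc(O)c2c(c1)OC(O)CC2=O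
F2 | step 2 | 5-hydroxy-7-methoxy-4H-chromen-4-one | COc1cc(O)c2c(c1)OC=CC2=O
F3 | step 1 | 1-[2-hydroxy-4-methoxy-6-(methoxymethoxy)phenyl]ethan-1-one | COCOc1cc(OC)cc(O)c1C(C)=O
F4 | step 1 | (E)-3-[3,4-bis(benzyloxy)phenyl]-1-[2-hydroxy-4-methoxy-6-(methoxymethoxy)phenyl]prop-2-en-1-one | COCOc1cc(OC)cc(O)c1C(=O)/C=C/c1ccc(OCc2ccccc2)c(OCc2ccccc2)c1
F5 | step 3 | (2R,3R)-2-[3,4-bis(benzyloxy)phenyl]-7-methoxy-4-oxochromane-3,5-diyl diacetate | COc1cc(OC(C)=O)c2c(c1)O[C@H](c1ccc(OCc3ccccc3)c(OCc3ccccc3)c1)[C@@H](OC(C)=O)C2=O
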